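The easy step came first: I turned percent of G into molarity, since the earlier runs differ in charge.

| setting | larch | alder | winter | midnight | dawn |
|---|---|---|---|---|---|
| G | 0.028 M | 0.15 M | 0.025 M | 0.050 M | 0.10 M |
| remark | run made earlier | run made earlier |  |  |  |
| time |  |  | 3.0 h | 3.0 h | 3.0 h |

| run | time / min | Q / % | G / % |
|---|---|---|---|
| larch | 20.0 | 0 | 93.0 |
| larch | 40.0 | 0.9 | 85.6 |
| larch | 50.0 | 1.5 | 79.9 |
| larch | 80.0 | 2.0 | 70.6 |
| larch | 90.0 | 4.7 | 65.3 |
| larch | 120 | 9.8 | 56.2 |
| alder | 6.00 | 0 | 100.6 |
| alder | 20.0 | 2.1 | 98.1 |
| alder | 40.0 | 0 | 97.1 |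
| alder | 50.0 | 0 | 95.3 |
| alder | 80.0 | 1.0 | 94.5 |
| alder | 90.0 | 0.4 | 93.2 |
| alder | 120 | 0.6 | 94.2 |

(standard deviation of a reading: 1 percentage point)

- solid, in amounts per volume of the solution: G
- on the list of suspects stand: L <-> J; J -> E; X <-> D; L -> Q; X -> L; G <-> X
- at the start none of G is in solution
- "hardly changes" means that all values lie within two and a half points (for a concentration: within two and a half percent of the largest)

1. [Q] at the end for winter, midnight, dawn, in this order
2. how that number moves from the first to the last of them (falls, then rises / hardly changes / rises, then falls / falls all the way / rises all the way)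

At 40.0 min, larch had lost 0.00403 M of G and alder 0.00435 M, and one point of scatter in alder is 0.00150 M. I therefore treated the solid as feeding the solution at a steady rate, whatever its charge, a zero-order draw, and read that rate from the last larch reading:

draw = 0.0123 M / 120 min = 1.02 × 10⁻⁴ M/min

Then I turned the question round. On this picture of a steady draw, a row that moved needed winter, the smallest charge, to lose its solid before the end. So I needed the call on the solid, the G that the draw takes from a flask by the end of the run, to reach the charge of winter:

call = draw × 3.0 h = 0.0184 M

That is 73.6% of the charge of winter. Going round once more, I put this answer back in. By this reckoning winter kept 0.00660 M of G at the end, so the estimate did not undo the steady draw I had assumed. The call stood below every charge, so I expected a flat row, with cQ below the call.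

The forecast gave 0.0065 M, 0.0065 M and 0.0065 M, hardly changes, because, in its words, “Solid persists in all three runs”.

The flask gave 0.00519 M, 0.00519 M and 0.00519 M, so cQ hardly changes.

    L ⇌ J (K = 0.320, k = 0.00222 /min)
    J → E (k = 0.00736 /min)
    X ⇌ D (K = 1.87, k = 0.0415 /min)
    L → Q (k = 0.0131 /min)
    X → L (k = 0.0252 /min)
    G ⇌ X, rate k6*(cs6 - [X]) while solid is left; crystals form when [X] > cs6 (solubility = 15.0 mM, k = 0.00779 /min)

In the midnight flask the local order of cQ in the charge of G was 3.5 × 10⁻⁵. The call left 26.4% of the charge as G in winter, where the flask held 28.2%. In dawn it left 81.6%, and the flask held 82.1%.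

(Readings and results stem from a simulated flask with made-up constants, noise included.)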